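**Retrosynthetic overview**
- Ring atoms are numbered O1–O2–C3–C4–C5–C6 (C3 carries CH3 and the propanoic acid chain, C6 carries CH3 and the 8-phenyloctyl chain). Target acid ⇐ methyl ester (saponification) ⇐ 3,6-dihydro-1,2-dioxine (diimide); the C4=C5 double bond is a temporary oxidation level.
- Key disconnection: ring bond C5–C6, made by a catalytic asymmetric vinylsilane-terminated peroxycarbenium (peroxy-silyl-Prins) cyclisation of an acyclic methoxy peroxyketal. This is the only ring-forming step (1,2-dioxine ring; the phenyl ring is bought).
- Enabling feature: C6 is a fully substituted, peroxy-bearing carbon at the ketone oxidation level (the masked carbonyl of 10-phenyldecan-2-one, joined to C3 through O1–O2), so it can be ionised to a peroxycarbenium ion; C5 is carried as the silicon-bearing carbon of a (Z)-vinylsilane on C3.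
- Peroxyketal ⇐ racemic tertiary allylic hydroperoxide (Schenck ene reaction of an allylsilane from Wittig olefination of methyl levulinate) + dimethyl ketal of 10-phenyldecan-2-one (PhMgBr + 10-bromodec-1-ene, then Wacker oxidation).
- Stereochemistry: C6 is set in the key step by a chiral counter-anion; C3 comes racemic from the ene reaction and is sorted in the same step, which turns the two enantiomers into separable diastereomers, of which only the (3S,6S)-dihydrodioxine is carried on.

Key step: step 8

Assumption: the target is read as 3-[(3R,6S)-3,6-dimethyl-6-(8-phenyloctyl)-1,2-dioxan-3-yl]propanoic acid (trans-3,6-dimethyl), and the (S,S) enantiomer of the acid catalyst in step 8 is assumed to deliver 6S (otherwise its mirror image is used).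

Step 1
Reactants: 1 methyltriphenylphosphonium bromide; 2 (iodomethyl)trimethylsilane
Product: 4 [2-(trimethylsilyl)ethyl]triphenylphosphonium iodide, via methylidenetriphenylphosphorane 3 (not isolated)
Conditions: n-BuLi (1.0 equiv), THF, 0 °C; then 2, 0 °C → rt
Reagents that add atoms: none
Why: The unstabilised ylide 3 should be C-alkylated by the primary α-silyl iodide (SN2), the established entry to the β-silylethyl phosphonium salt used for allylsilane Wittig reactions.

Step 2
Reactants: 4 [2-(trimethylsilyl)ethyl]triphenylphosphonium iodide; 5 methyl 4-oxopentanoate (methyl levulinate)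
Product: 7 methyl 4-methyl-6-(trimethylsilyl)hex-4-enoate (E/Z mixture), via [2-(trimethylsilyl)ethylidene]triphenylphosphorane 6 (not isolated)
Conditions: NaN(SiMe3)2, THF, 0 °C; then 5, −78 °C → rt
Reagents that add atoms: none
Why: Wittig olefination of the ketone, which is more electrophilic than the ester, by the non-stabilised β-silyl ylide should give the allylsilane, and the alkene geometry is irrelevant because this double bond is moved in step 3.

Step 3
Reactants: 7 methyl 4-methyl-6-(trimethylsilyl)hex-4-enoate
Product: 8 methyl (Z)-4-hydroperoxy-4-methyl-6-(trimethylsilyl)hex-5-enoate (racemic)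
Conditions: O2, hν (visible), tetraphenylporphyrin (cat.), CH2Cl2, −20 °C
Reagents that add atoms: dioxygen (as singlet oxygen), O=O
Why: In this Schenck ene reaction of an allylsilane, oxygen should bond to the trisubstituted carbon remote from silicon (the charge developing at the other alkene carbon is stabilised by the β-C–Si bond) and remove the inward-pointing hydrogen of the CH2Si group, giving the tertiary allylic hydroperoxide with a (Z)-vinylsilane; the new stereocentre (future C3) is formed racemic.

Step 4
Reactants: 9 phenylmagnesium bromide; 10 10-bromodec-1-ene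
Product: 11 10-phenyldec-1-ene
Conditions: FeCl3 (5 mol %), TMEDA, THF, 0 °C, slow addition of 9
Reagents that add atoms: none
Why: Iron-catalysed Kumada-type cross-coupling of an aryl Grignard reagent with a primary alkyl bromide should proceed without touching the remote terminal alkene.

Step 5
Reactants: 11 10-phenyldec-1-ene
Product: 12 10-phenyldecan-2-one
Conditions: PdCl2 (10 mol %), CuCl (20 mol %), O2 (1 atm), DMF/H2O 7:1, rt
Reagents that add atoms: water, O
Why: Tsuji–Wacker oxidation of a terminal alkene should give the methyl ketone with Markovnikov selectivity.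

Step 6
Reactants: 12 10-phenyldecan-2-one
Product: 13 2,2-dimethoxy-10-phenyldecane
Conditions: HC(OMe)3, MeOH, p-TsOH·H2O (cat.), rt; Et3N
Reagents that add atoms: trimethyl orthoformate, COC(OC)OC
Why: Acid-catalysed ketalisation should go to completion because the orthoester consumes the water formed.

Step 7
Reactants: 8 methyl (Z)-4-hydroperoxy-4-methyl-6-(trimethylsilyl)hex-5-enoate; 13 2,2-dimethoxy-10-phenyldecane
Product: 14 methyl (Z)-4-[(2-methoxy-10-phenyldecan-2-yl)peroxy]-4-methyl-6-(trimethylsilyl)hex-5-enoate (racemic, both ketal epimers)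
Conditions: PPTS (10 mol %), 5 Å MS, CH2Cl2, 0 °C → rt
Reagents that add atoms: none
Why: Mild acid-catalysed exchange of one methoxy group of the ketal for the hydroperoxide (monoperoxyketal formation, the usual way to cap a hydroperoxide) should join the two fragments through O1–O2, and the configuration of the ketal carbon does not matter because it becomes planar in step 8.

Step 8
Reactants: 14 methyl (Z)-4-[(2-methoxy-10-phenyldecan-2-yl)peroxy]-4-methyl-6-(trimethylsilyl)hex-5-enoate
Product: 16 methyl 3-[(3S,6S)-3,6-dimethyl-6-(8-phenyloctyl)-3,6-dihydro-1,2-dioxin-3-yl]propanoate, via peroxycarbenium ion 15 (not isolated)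
Conditions: (S,S)-IDPi (BINOL-derived imidodiphosphorimidate Brønsted acid with 3,3'-aryl groups and N-triflyl groups on phosphorus, 5 mol %), 4 Å MS, CH2Cl2, −78 → −40 °C; Et3N; chromatography on SiO2
Reagents that add atoms: none
Why: Proposed new method: the acid (after the first turnover its N-silylated form) activates the methoxy group of 14, which leaves as MeOH/Me3SiOMe to give peroxycarbenium ion 15 paired with the confined chiral anion; the (Z)-vinylsilane attacks the carbenium carbon (ring C6) through its silicon-bearing carbon (ring C5), and the β-silyl cation at C4 loses Me3Si+ to the anion, which regenerates the silylated catalyst. Closest known reaction types are vinylsilane-terminated oxocarbenium cyclisations to 5,6-dihydro-2H-pyrans (silyl-Prins), Lewis acid-mediated Hosomi–Sakurai allylation of monoperoxyketals through peroxycarbenium ions, and IDPi-catalysed asymmetric Prins cyclisations and additions to aliphatic oxocarbenium ions; combining a peroxycarbenium ion with a vinylsilane and with a chiral anion is new. The 1,2-dioxine ring closes 6-endo-trig with respect to the vinylsilane (both alkene carbons and the O1=C6 unit end up in the ring), and the Z geometry, silicon cis to C3, lets the C–Si bond align with the developing empty orbital at C4 and gives the cis ring alkene. The step needs ionisation at the ketal carbon and not at the tertiary allylic C3–O2 bond, secured by the basic methoxy oxygen and the oxygen-stabilised cation, and ipso attack of the alkene, secured by the β-silicon effect. The new stereocentre C6 is set by the chiral counter-anion, which has to tell CH3 from the CH2 chain on the carbenium carbon as such confined anions do for small methyl ketones; the substrate gives no bias of its own because both fully substituted carbons carry CH3 and a primary alkyl group. C3 is not touched, so the (S) enantiomer of 14 should give 16 and the (R) enantiomer its (3R,6S) diastereomer, and their separation on silica resolves the racemate in the same operation at the cost of the half of the material that carries the wrong C3 configuration.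

Step 9
Reactants: 16 methyl 3-[(3S,6S)-3,6-dimethyl-6-(8-phenyloctyl)-3,6-dihydro-1,2-dioxin-3-yl]propanoate
Product: 17 methyl 3-[(3R,6S)-3,6-dimethyl-6-(8-phenyloctyl)-1,2-dioxan-3-yl]propanoate
Conditions: KO2CN=NCO2K (potassium azodicarboxylate, excess), AcOH, MeOH/CH2Cl2, 0 °C → rt
Reagents that add atoms: none
Why: Diimide generated in situ should transfer H2 to the cis ring alkene in a concerted step that leaves the O–O bond intact, the standard reduction of 3,6-dihydro-1,2-dioxines to 1,2-dioxanes; no stereocentre is touched (the C3 descriptor changes only because C4 becomes CH2).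

Step 10
Reactants: 17 methyl 3-[(3R,6S)-3,6-dimethyl-6-(8-phenyloctyl)-1,2-dioxan-3-yl]propanoate
Product: 18 3-[(3R,6S)-3,6-dimethyl-6-(8-phenyloctyl)-1,2-dioxan-3-yl]propanoic acid (CNP0390528.1)
Conditions: LiOH, THF/H2O 3:1, 0 °C → rt; then 1 M HCl to pH 3
Reagents that add atoms: lithium hydroxide, [Li+].[OH-]
Why: Saponification of the methyl ester should be clean because the di-tertiary peroxide has no α-hydrogen and so cannot undergo base-induced Kornblum–DeLaMare fragmentation.

**Compound list**
1 | methyltriphenylphosphonium bromide | C[P+](c1ccccc1)(c1ccccc1)c1ccccc1.[Br-] | starting material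
2 | (iodomethyl)trimethylsilane | C[Si](C)(C)CI | starting material
3 | methylidenetriphenylphosphorane | C=P(c1ccccc1)(c1ccccc1)c1ccccc1 | intermediate (not isolated)
4 | [2-(trimethylsilyl)ethyl]triphenylphosphonium iodide | C[Si](C)(C)CC[P+](c1ccccc1)(c1ccccc1)c1ccccc1.[I-] | intermediate
5 | methyl 4-oxopentanoate (methyl levulinate) | CC(=O)CCC(=O)OC | starting material
6 | [2-(trimethylsilyl)ethylidene]triphenylphosphorane | C[Si](C)(C)CC=P(c1ccccc1)(c1ccccc1)c1ccccc1 | intermediate (not isolated)
7 | methyl 4-methyl-6-(trimethylsilyl)hex-4-enoate (E/Z mixture) | COC(=O)CCC(C)=CC[Si](C)(C)C | intermediate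
8 | methyl (Z)-4-hydroperoxy-4-methyl-6-(trimethylsilyl)hex-5-enoate (racemic) | COC(=O)CCC(C)(OO)/C=C\[Si](C)(C)C | intermediate
9 | phenylmagnesium bromide | Br[Mg]c1ccccc1 | starting material
10 | 10-bromodec-1-ene | C=CCCCCCCCCBr | starting material
11 | 10-phenyldec-1-ene | C=CCCCCCCCCc1ccccc1 | intermediate
12 | 10-phenyldecan-2-one | CC(=O)CCCCCCCCc1ccccc1 | intermediate
13 | 2,2-dimethoxy-10-phenyldecane | COC(C)(OC)CCCCCCCCc1ccccc1 | intermediate
14 | methyl (Z)-4-[(2-methoxy-10-phenyldecan-2-yl)peroxy]-4-methyl-6-(trimethylsilyl)hex-5-enoate (racemic, both ketal epimers) | COC(=O)CCC(C)(OOC(C)(OC)CCCCCCCCc1ccccc1)/C=C\[Si](C)(C)C | intermediate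
15 | peroxycarbenium ion from 14 by loss of methoxide (cation, paired with the catalyst anion) | COC(=O)CCC(C)(O[O+]=C(C)CCCCCCCCc1ccccc1)/C=C\[Si](C)(C)C | intermediate (not isolated)
16 | methyl 3-[(3S,6S)-3,6-dimethyl-6-(8-phenyloctyl)-3,6-dihydro-1,2-dioxin-3-yl]propanoate | C[C@]1(CCCCCCCCc2ccccc2)C=C[C@](C)(CCC(=O)OC)OO1 | intermediate
17 | methyl 3-[(3R,6S)-3,6-dimethyl-6-(8-phenyloctyl)-1,2-dioxan-3-yl]propanoate | C[C@]1(CCCCCCCCc2ccccc2)CC[C@](C)(CCC(=O)OC)OO1 | intermediate
18 | 3-[(3R,6S)-3,6-dimethyl-6-(8-phenyloctyl)-1,2-dioxan-3-yl]propanoic acid | C[C@]1(CCCCCCCCc2ccccc2)CC[C@](C)(CCC(=O)O)OO1 | target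

**Step count**
Total: 10 steps. Longest linear sequence: 7 steps (1, 2, 3, 7, 8, 9, 10; the ketone branch 4, 5, 6, 7, 8, 9, 10 is equally long).

**Steps most likely to fail**

Step 8. The peroxycarbenium ion may fragment before it is trapped (Hock-type O–O heterolysis, ionisation of the tertiary allylic C3–O2 bond, or protodesilylation of the vinylsilane), and if the ring closes, the counter-anion may fail to control the face of C6. The fallback uses only known chemistry (acid-catalysed double perhydrolysis of a di-tertiary 1,4-diol); it sets out from ketone 12 and comes back at 18. Addition of the Grignard reagent of 2-(2-bromoethyl)-2-methyl-1,3-dioxolane to 12 would give 3-methyl-1-(2-methyl-1,3-dioxolan-2-yl)-11-phenylundecan-3-ol F1. Ketal hydrolysis (PPTS, acetone/H2O) would give 5-hydroxy-5-methyl-13-phenyltridecan-2-one F2, and excess but-3-enylmagnesium bromide would then give 5,8-dimethyl-16-phenylhexadec-1-ene-5,8-diol F3. Treatment with 50% H2O2 and catalytic H2SO4 would close 3-(but-3-enyl)-3,6-dimethyl-6-(8-phenyloctyl)-1,2-dioxane F4 as a stereoisomer mixture. Ozonolysis (O3, CH2Cl2/MeOH, −78 °C; Me2S) would give 3-[3,6-dimethyl-6-(8-phenyloctyl)-1,2-dioxan-3-yl]propanal F5, and Pinnick oxidation would give 3-[3,6-dimethyl-6-(8-phenyloctyl)-1,2-dioxan-3-yl]propanoic acid (stereoisomer mixture) F6. The trans-dimethyl racemate would be separated by chromatography and resolved (salt with (S)-1-phenylethylamine or chiral-phase HPLC) to reach 18.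

Step 3. Singlet oxygen may abstract hydrogen from the C4 methyl group or the chain CH2 instead of the CH2Si group (regioisomeric secondary hydroperoxides), silicon may migrate to oxygen, or the E-vinylsilane may form. The fallback sets out from methyl levulinate 5 and comes back at 8. Addition of (trimethylsilyl)ethynylmagnesium bromide with lactonisation would give 5-methyl-5-[(trimethylsilyl)ethynyl]oxolan-2-one F7. Lindlar semihydrogenation (H2, Pd/CaCO3 poisoned with Pb(OAc)2, quinoline) would give 5-methyl-5-[(Z)-2-(trimethylsilyl)ethenyl]oxolan-2-one F8. Acid-catalysed SN1 perhydrolysis of the tertiary allylic C–O bond (50% H2O2, cat. H2SO4, Et2O, 0 °C) would give (Z)-4-hydroperoxy-4-methyl-6-(trimethylsilyl)hex-5-enoic acid F9, and methylation with Me3SiCHN2 would return to 8.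

Step 7. Acid-induced Hock cleavage of the tertiary allylic hydroperoxide or protodesilylation may outrun the slow exchange at the hindered ketal. The fallback sets out from ketal 13 and comes back at 14. Silyl triflate-mediated elimination of methanol (Me3SiOTf, i-Pr2NEt, CH2Cl2, −20 °C) would give the enol ether 2-methoxy-10-phenyldec-1-ene F10, and kinetically controlled Markovnikov addition of hydroperoxide 8 to it (PPTS 1 mol %, CH2Cl2, −20 °C) would return to 14.

Further compounds
F1 | step 8 | 3-methyl-1-(2-methyl-1,3-dioxolan-2-yl)-11-phenylundecan-3-ol | CC(O)(CCCCCCCCc1ccccc1)CCC1(C)OCCO1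
F2 | step 8 | 5-hydroxy-5-methyl-13-phenyltridecan-2-one | CC(=O)CCC(C)(O)CCCCCCCCc1ccccc1
F3 | step 8 | 5,8-dimethyl-16-phenylhexadec-1-ene-5,8-diol | C=CCCC(C)(O)CCC(C)(O)CCCCCCCCc1ccccc1
F4 | step 8 | 3-(but-3-enyl)-3,6-dimethyl-6-(8-phenyloctyl)-1,2-dioxane (stereoisomer mixture) | C=CCCC1(C)CCC(C)(CCCCCCCCc2ccccc2)OO1
F5 | step 8 | 3-[3,6-dimethyl-6-(8-phenyloctyl)-1,2-dioxan-3-yl]propanal (stereoisomer mixture) | O=CCCC1(C)CCC(C)(CCCCCCCCc2ccccc2)OO1
F6 | step 8 | 3-[3,6-dimethyl-6-(8-phenyloctyl)-1,2-dioxan-3-yl]propanoic acid (stereoisomer mixture) | OC(=O)CCC1(C)CCC(C)(CCCCCCCCc2ccccc2)OO1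
F7 | step 3 | 5-methyl-5-[(trimethylsilyl)ethynyl]oxolan-2-one | C[Si](C)(C)C#CC1(C)CCC(=O)O1
F8 | step 3 | 5-methyl-5-[(Z)-2-(trimethylsilyl)ethenyl]oxolan-2-one | C[Si](C)(C)/C=C\C1(C)CCC(=O)O1
F9 | step 3 | (Z)-4-hydroperoxy-4-methyl-6-(trimethylsilyl)hex-5-enoic acid | C[Si](C)(C)/C=C\C(C)(CCC(=O)O)OO
F10 | step 7 | 2-methoxy-10-phenyldec-1-ene | C=C(OC)CCCCCCCCc1ccccc1
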